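Its constants are invented; the result is computed.

You asked for a quick number and your hunch was that 12 h might be too short, so I turned the constants into half-lives at the charged amounts.

    acidic substrate + free base ⇌ protonated base + anion, settled at all times (K1 = 2.1)
    electrophile + anion → product (k2 = 0.0549 M⁻¹ s⁻¹)
    solid electrophile ⇌ electrophile, rate k3*(cs3 - [electrophile]) while solid is left; crystals form when [electrophile] > cs3 (cs3 = 13 mM, k3 = 0.00604 s⁻¹)
    protic impurity + free base → quenched reagent (k4 = 0.102 M⁻¹ s⁻¹)

acidic substrate 20 mM; free base 22.0 mM; solid electrophile 60.0 mM; protic impurity 6.00 mM; time 12 h

- product at 12 h, in percent of the acidic substrate charged
- concentration of electrophile in solution at 12 h, in percent of saturation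

The protic impurity, with free base as charged, had a half-life of 0.086 h. The solid's approach to saturation had one of

ln(2)/k3 = 0.0319 h

and the anion, by its step to product alone with [electrophile] at saturation, had one of

ln(2)/(k2·cs3) = 0.270 h

Each was far shorter than the run, so I expected the clock not to stop this flask, and I looked at what the free base could pay for.

Each unit of free base ends as protonated base or as quenched reagent, and the quenched reagent cannot exceed the protic impurity charged. I therefore reckoned the spare base, the free base charged less all the protic impurity charged, 16.0 mM:

spare base = 22.0 mM − 6.00 mM = 16.0 mM

This is less than the acidic substrate charged, which makes free base the limiting reagent. Once free base and anion are both used up, the spare base is the least the product can reach, and I committed to 80.0%.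

Product and a saturated solution together need at most 33.0 mM of the 60.0 mM of solid electrophile, so I gave 100% of saturation.

The forecast stood a little above me on yield, with 82% and 100%, on this ground: “The base is the limiting reagent”.

The flask gave 81.9% and >99.9%. At 12 h it held 16.4 mM of protonated base, above the spare base, and 6.5% of its protic impurity remained. The neighbouring flask charged with 10 mM of protic impurity has a spare base of 12.0 mM, or 60.0% of the acidic substrate. That neighbour ended with 13.7 mM of protonated base and 68.7% of product, with 17% of its protic impurity remaining.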